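**Plan**
Retrosynthesis: cut the C3 ester first (acid 25 from 3-methylfuran-2(5H)-one and angelic acid), then the C7=C11 alkene (acetone aldol), then the C3–O, C9–O, C4–H and C10–H bonds together with C4–C15, and last the C5–C6 and C9–C10 bonds of ring B.
Enabling feature: quaternary C5 of ring A is flanked by C4 and C10, and the ring B carbonyl C8 is 1,5 to C4 and β to C10; this is the retron of a Michael/aldol (Robinson) annulation of 2-methylcyclohexane-1,3-dione with methyl vinyl ketone (C6–C9).
Forward: ring A is bought as the dione, ring B is closed onto it in one flask, C15 is added at the spared C4 carbonyl, one double hydroboration oxygenates C3 and C9, then C11–C13 (acetone) and the side chain are attached.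
Stereochemistry: C5 from L-proline desymmetrisation of the two enantiotopic carbonyls; C3, C4, C9 and C10 from hydroboration of both ring alkenes anti to the C5 methyl; both Z alkenes of the side chain from a butenolide ring and from angelic acid.

Key step: step 1

Remark: eremophilane numbering is used for the decalin (ring A = C1–C5 and C10, ring B = C5–C10, C14 = CH3 on C5, C15 = CH3 on C4, C11–C13 = isopropylidene on C7); β is the face of the C5 methyl; a one-pot sequence is counted as one step.

Step 1
Reactants: 1 2-methylcyclohexane-1,3-dione; 2 methyl vinyl ketone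
Product: 5 (S)-Wieland–Miescher ketone, via Michael triketone 3 (not isolated), via bicyclic ketol 4 (not isolated)
Conditions: L-proline (35 mol %), DMSO, 35 °C, one pot
Reagents that add atoms: none
Why: Michael addition of the enolised dione (C5) to the terminal carbon (C6) of 2 gives the achiral triketone 3, whose side-chain methyl ketone forms an enamine with L-proline that attacks one of the two enantiotopic ring carbonyls (C10) through C9, and dehydration of ketol 4 gives the enone, so both the C5–C6 and the C9–C10 bond and all of ring B arise in one flask. The closest known reaction type is the proline-catalysed Hajos–Parrish–Eder–Sauer–Wiechert form of the Robinson annulation, run as the known one-pot Michael/aldol condensation. Ring B closes by a 6-(enolendo)-exo-trig intramolecular aldol addition. The only stereocentre that remains, quaternary C5, is controlled by the catalyst: in the chair-like enamine transition state the proline carboxylic acid hydrogen-bonds to the carbonyl under attack, and the L enantiomer selects the carbonyl that leads to the S configuration. The step needs enantiotopic-group selectivity and a single annulation; the mirror symmetry of the 2,2-disubstituted 1,3-dione makes C4 and C10 differ only in handedness, only the C9 enamine can reach a ring carbonyl through a six-membered transition state, and quaternary C5 cannot react twice. The untouched C4 carbonyl is the handle for C3 and C15, and the enantiomeric purity of 5 can be raised by crystallisation if required.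

Step 2
Reactants: 5 (S)-Wieland–Miescher ketone
Product: 6 C8 dithiolane of 5 with the C4 ketone free
Conditions: HSCH2CH2SH, p-TsOH·H2O (cat.), AcOH, rt
Reagents that add atoms: ethane-1,2-dithiol, SCCS
Why: Acid-catalysed dithioketalisation takes place at the conjugated C8 carbonyl and not at the neopentyl C4 ketone next to quaternary C5, a selectivity known for this diketone, and unlike O-ketalisation it leaves the C9=C10 alkene in place for step 5.

Step 3
Reactants: 6 C8 dithiolane ketone
Product: 8 C3=C4 enol triflate, via potassium enolate 7 (not isolated)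
Conditions: KN(SiMe3)2, THF, −78 °C; then PhNTf2, −78 °C to rt
Reagents that add atoms: N-phenylbis(trifluoromethanesulfonimide), O=S(=O)(N(c1ccccc1)S(=O)(=O)C(F)(F)F)C(F)(F)F
Why: Enol triflate formation: the C4 ketone can enolise only toward C3 because C5 is quaternary, so deprotonation and O-sulfonylation of enolate 7 give a single regioisomer.

Step 4
Reactants: 8 enol triflate
Product: 9 4-methyl-3,9-diene dithiolane
Conditions: MeMgBr, Fe(acac)3 (5 mol %), THF/NMP, −30 to 0 °C
Reagents that add atoms: methylmagnesium bromide, C[Mg]Br
Why: Iron-catalysed Kumada-type cross-coupling of an alkenyl triflate with a Grignard reagent replaces OTf by CH3 (C15), keeps the alkene at C3=C4 and tolerates the dithiolane.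

Step 5
Reactants: 9 diene dithiolane
Product: 11 3α,9α-diol with 4β-CH3 and 10α-H, via bis-alkylborane 10 (not isolated)
Conditions: BH3·THF (excess), THF, 0 °C to rt; then 3 M NaOH, 30% H2O2, 0 °C
Reagents that add atoms: hydrogen peroxide, OO
Why: Hydroboration–oxidation: BH3 adds syn to the α face of both trisubstituted alkenes because the axial C5 methyl shields the β face of rings A and B (the outcome known for steroidal 4-enes, which give the 4α-ol with 5α-H), boron goes to the less substituted C3 and C9, and oxidation with retention sets C3 (α-OH), C4 (β-CH3), C9 (α-OH) and C10 (α-H, trans ring fusion) in one step.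

Step 6
Reactants: 11 diol dithiolane
Product: 14 9α-silyl ether with free 3α-hydroxyl, via C3 triethylsilyl ether 12 (not isolated), via bis-silyl ether 13 (not isolated)
Conditions: Et3SiCl (1.05 equiv), imidazole, CH2Cl2, −20 °C; then t-BuMe2SiOTf, 2,6-lutidine, 0 °C; then MeOH, PPTS, rt
Reagents that add atoms: tert-butyldimethylsilyl trifluoromethanesulfonate, CC(C)(C)[Si](C)(C)OS(=O)(=O)C(F)(F)F
Why: Site-selective silylation with temporary protection: the C9 hydroxyl is screened by the neighbouring spiro-dithiolane, so Et3SiCl reacts only at C3–OH, the more forcing silyl triflate then caps C9–OH, and mild acid methanolysis removes only the labile triethylsilyl ether.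

Step 7
Reactants: 14 dithiolane silyl ether
Product: 15 3α-hydroxy-9α-silyloxy C8 ketone
Conditions: PhI(OCOCF3)2, MeCN/H2O 9:1, 0 °C
Reagents that add atoms: water, O
Why: Oxidative hydrolysis of the dithioketal with a hypervalent iodine reagent (S-activation, then attack of water) unmasks the C8 ketone under near-neutral conditions that spare the silyl ether and the free alcohol.

Step 8
Reactants: 15 hydroxy ketone
Product: 17 C7 acetone aldol adduct, via dilithium alkoxide enolate 16 (not isolated)
Conditions: LiN(iPr)2 (2.2 equiv), THF, −78 °C; then acetone; AcOH quench at −78 °C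
Reagents that add atoms: acetone, CC(C)=O
Why: Aldol addition of a kinetic lithium enolate: after the C3 hydroxyl is deprotonated the amide base removes a proton from the C7 methylene and not from the hindered siloxy-bearing C9, and enolate 16 adds to acetone to bring in C11–C13, the new C7 centre being removed in step 9.

Step 9
Reactants: 17 aldol adduct
Product: 18 3α-hydroxy-9α-silyloxy isopropylidene enone
Conditions: p-TsOH·H2O (cat.), benzene, 50 °C
Reagents that add atoms: none
Why: Acid-catalysed dehydration of the tertiary β-hydroxy ketone (completion of the aldol condensation) gives the thermodynamically preferred conjugated tetrasubstituted isopropylidene enone and creates no stereocentre.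

Step 10
Reactants: 19 3-methylfuran-2(5H)-one
Product: 21 4-methoxybenzyl (Z)-4-hydroxy-2-methylbut-2-enoate, via sodium hydroxy carboxylate 20 (not isolated)
Conditions: NaOH (1.0 equiv), H2O/MeOH, rt, evaporate; then 4-MeOC6H4CH2Cl, NaI (cat.), DMF, rt
Reagents that add atoms: sodium hydroxide, [Na+].[OH-]; 4-methoxybenzyl chloride, COc1ccc(CCl)cc1
Why: Saponification of the butenolide followed by SN2 O-alkylation of the carboxylate: the Z geometry is fixed by the five-membered ring of 19 and is kept because the carboxyl group is esterified without ever being acidified.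

Step 11
Reactants: 21 hydroxy ester; 22 angelic acid
Product: 24 4-methoxybenzyl (Z)-4-(angeloyloxy)-2-methylbut-2-enoate, via Yamaguchi mixed anhydride 23 (not isolated)
Conditions: 22, 2,4,6-Cl3C6H2COCl, Et3N, toluene, rt; then 21, DMAP, 0 °C
Reagents that add atoms: none
Why: Yamaguchi esterification: mixed anhydride 23 acylates the unhindered primary allylic alcohol rapidly under DMAP catalysis, a protocol known to keep the Z geometry of angelates.

Step 12
Reactants: 24 diester
Product: 25 (Z)-4-(angeloyloxy)-2-methylbut-2-enoic acid
Conditions: CF3CO2H, anisole, CH2Cl2, 0 °C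
Reagents that add atoms: none
Why: Acidolysis of the 4-methoxybenzyl ester (SN1 cleavage with anisole as cation trap) frees the carboxylic acid without hydrolysing the allylic angelate or touching either Z alkene.

Step 13
Reactants: 18 hydroxy enone; 25 side-chain acid
Product: 27 9-O-silyl ether of the target, via mixed anhydride 26 (not isolated)
Conditions: 25, 2,4,6-Cl3C6H2COCl, Et3N, toluene, rt; then 18, DMAP, rt to 40 °C
Reagents that add atoms: none
Why: Yamaguchi esterification of the only free hydroxyl, the equatorial C3–OH, by mixed anhydride 26 proceeds with retention at C3, and no site selectivity is needed because the C9 oxygen is silylated.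

Step 14
Reactants: 27 silyl-protected ester
Product: 28 CNP0308665.1
Conditions: HF·pyridine, THF/pyridine, 0 °C to rt
Reagents that add atoms: none
Why: Fluoride-induced desilylation with buffered HF removes the α-keto silyl ether under mildly acidic conditions that leave the two unsaturated esters, the enone and all stereocentres untouched.

**Compound list**
1 | 2-methylcyclohexane-1,3-dione | CC1C(=O)CCCC1=O | starting material
2 | methyl vinyl ketone (but-3-en-2-one) | CC(=O)C=C | starting material
3 | 2-methyl-2-(3-oxobutyl)cyclohexane-1,3-dione (Michael triketone) | CC(=O)CCC1(C)C(=O)CCCC1=O | intermediate (not isolated)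
4 | cis-fused ketol, 4a-hydroxy-8a-methyloctahydronaphthalene-1,6-dione, OH cis to CH3 | C1CC[C@]2(O)CC(=O)CC[C@]2(C)C1=O | intermediate (not isolated)
5 | (S)-8a-methyl-3,4,8,8a-tetrahydronaphthalene-1,6(2H,7H)-dione, (S)-Wieland–Miescher ketone (C4 ketone, C8 enone, C9=C10) | C[C@]12CCC(=O)C=C1CCCC2=O | intermediate
6 | spiro-1,3-dithiolane at C8 of 5; C4 ketone free, C9=C10 kept, C5 as in 5 | O=C1CCCC2=CC3(SCCS3)CC[C@]12C | intermediate
7 | potassium C3=C4 enolate of 6 | [K+].[O-]C1=CCCC2=CC3(SCCS3)CC[C@]12C | intermediate (not isolated)
8 | C4 enol triflate (C3=C4, C9=C10, C8 dithiolane) | FC(F)(F)S(=O)(=O)OC1=CCCC2=CC3(SCCS3)CC[C@]12C | intermediate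
9 | 4,5-dimethyl-3,9-diene with C8 dithiolane | CC1=CCCC2=CC3(SCCS3)CC[C@]12C | intermediate
10 | 3α,9α-bis(boryl) adduct of 9 (4β-CH3, 10α-H), formal monoalkylborane form | B[C@@H]1CC[C@H]2[C@H](B)C3(SCCS3)CC[C@]2(C)[C@H]1C | intermediate (not isolated)
11 | 8,8-ethylenedithio-4β,5β-dimethyl-trans-decalin-3α,9α-diol (10α-H) | O[C@@H]1CC[C@H]2[C@H](O)C3(SCCS3)CC[C@]2(C)[C@H]1C | intermediate
12 | 3-O-triethylsilyl ether of 11 | CC[Si](CC)(CC)O[C@@H]1CC[C@H]2[C@H](O)C3(SCCS3)CC[C@]2(C)[C@H]1C | intermediate (not isolated)
13 | 3-O-triethylsilyl 9-O-tert-butyldimethylsilyl ether of 11 | CC[Si](CC)(CC)O[C@@H]1CC[C@H]2[C@H](O[Si](C)(C)C(C)(C)C)C3(SCCS3)CC[C@]2(C)[C@H]1C | intermediate (not isolated)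
14 | 9α-(tert-butyldimethylsilyloxy)-8,8-ethylenedithio-4β,5β-dimethyl-trans-decalin-3α-ol | O[C@@H]1CC[C@H]2[C@H](O[Si](C)(C)C(C)(C)C)C3(SCCS3)CC[C@]2(C)[C@H]1C | intermediate
15 | 3α-hydroxy-9α-(tert-butyldimethylsilyloxy)-4β,5β-dimethyl-trans-decalin-8-one (10α-H) | O[C@@H]1CC[C@H]2[C@H](O[Si](C)(C)C(C)(C)C)C(=O)CC[C@]2(C)[C@H]1C | intermediate
16 | dilithium salt of 15: C3 alkoxide and C7=C8 enolate | [Li+].[Li+].[O-][C@@H]1CC[C@H]2[C@H](O[Si](C)(C)C(C)(C)C)C([O-])=CC[C@]2(C)[C@H]1C | intermediate (not isolated)
17 | 7-(2-hydroxypropan-2-yl) derivative of 15 (C7 epimers, inconsequential) | O[C@@H]1CC[C@H]2[C@H](O[Si](C)(C)C(C)(C)C)C(=O)C(C(C)(C)O)C[C@]2(C)[C@H]1C | intermediate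
18 | 3α-hydroxy-9α-(tert-butyldimethylsilyloxy)-trans-eremophil-7(11)-en-8-one (4β,5β-dimethyl, 10α-H) | O[C@@H]1CC[C@H]2[C@H](O[Si](C)(C)C(C)(C)C)C(=O)C(=C(C)C)C[C@]2(C)[C@H]1C | intermediate
19 | 3-methylfuran-2(5H)-one | CC1=CCOC1=O | starting material
20 | sodium (Z)-4-hydroxy-2-methylbut-2-enoate | [Na+].OC/C=C(/C)C(=O)[O-] | intermediate (not isolated)
21 | 4-methoxybenzyl (Z)-4-hydroxy-2-methylbut-2-enoate | OC/C=C(/C)C(=O)OCc1ccc(OC)cc1 | intermediate
22 | angelic acid, (Z)-2-methylbut-2-enoic acid | C/C=C(/C)C(=O)O | starting material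
23 | angelic 2,4,6-trichlorobenzoic mixed anhydride | C/C=C(/C)C(=O)OC(=O)c1c(Cl)cc(Cl)cc1Cl | intermediate (not isolated)
24 | 4-methoxybenzyl (Z)-4-[(Z)-2-methylbut-2-enoyloxy]-2-methylbut-2-enoate | C/C=C(/C)C(=O)OC/C=C(/C)C(=O)OCc1ccc(OC)cc1 | intermediate
25 | (Z)-4-[(Z)-2-methylbut-2-enoyloxy]-2-methylbut-2-enoic acid | C/C=C(/C)C(=O)OC/C=C(/C)C(=O)O | intermediate
26 | mixed anhydride of 25 with 2,4,6-trichlorobenzoic acid | C/C=C(/C)C(=O)OC/C=C(/C)C(=O)OC(=O)c1c(Cl)cc(Cl)cc1Cl | intermediate (not isolated)
27 | 9-O-tert-butyldimethylsilyl ether of the target (3α-ester, 9α-silyloxy) | C/C=C(/C)C(=O)OC/C=C(/C)C(=O)O[C@@H]1CC[C@H]2[C@H](O[Si](C)(C)C(C)(C)C)C(=O)C(=C(C)C)C[C@]2(C)[C@H]1C | intermediate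
28 | CNP0308665.1: 3α-[(Z)-4-(angeloyloxy)-2-methylbut-2-enoyloxy]-9α-hydroxy-trans-eremophil-7(11)-en-8-one | C/C=C(/C)C(=O)OC/C=C(/C)C(=O)O[C@@H]1CC[C@H]2[C@H](O)C(=O)C(=C(C)C)C[C@]2(C)[C@H]1C | target

**Step count and risks**
Total steps: 14. Longest linear sequence: 11 steps (steps 1 to 9, then 13 and 14); steps 10 to 12 make the side-chain acid.

Step 5 (double hydroboration). What may go wrong: the dithiolane may interfere, by binding borane, by slowing attack on the alkene next to the dithioketal carbon, or by sulfur oxidation in the peroxide stage, so that functionalisation is incomplete or unselective. The fallback sets out from 9 and comes back at 15, and replaces hydroboration by dissolving-metal reduction, enolate oxidation and reductive epoxide opening, all of which tolerate the C8 ketone. PhI(OCOCF3)2 in wet MeCN removes the dithiolane first and gives the 4,5-dimethyl dienone F1. Li in NH3/THF with t-BuOH, then Me3SiCl/Et3N, gives the trans-fused trimethylsilyl enol ether F2; the C10 carbanion is protonated anti to the C5 methyl and the C8=C9 enolate is trapped regiospecifically. Rubottom oxidation (mCPBA, 1 equiv, NaHCO3, −20 °C, α face; the enol ether reacts far faster than the ring A alkene) with mild acid work-up gives the 9α-hydroxy ketone F3. t-BuMe2SiOTf/2,6-lutidine gives the silyl ether F4. mCPBA then epoxidises the ring A alkene from the α face to the 3α,4α-epoxide F5. Cp2TiCl (trivalent titanium, made from Cp2TiCl2 and Zn) with 1,4-cyclohexadiene opens the epoxide homolytically at tertiary C4, and hydrogen-atom transfer to the α face of the C4 radical gives 15.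

Step 13 (esterification of C3–OH). What may go wrong: slow acylation of the hindered equatorial hydroxyl next to the C4 methyl gives the activated Z acid time to isomerise to the E isomer or to decompose. The fallback sets out from 18 and comes back at 27, and forms the ester by substitution with inversion, so the acid is the nucleophile and is never activated. Dess–Martin periodinane oxidises 18 to the 3-ketone F6. LiBH(s-Bu)3 at −78 °C attacks the C3 ketone from the α face, because the axial β trajectory is blocked by the C5 methyl and the C8 ketone is far more hindered, and gives the axial 3β-alcohol F7. Mitsunobu reaction of F7 with acid 25 (PPh3, DIAD, THF) then gives 27 with inversion at C3.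

Step 11 (acylation of hydroxy ester 21). What may go wrong: under the basic acylation conditions the Z-placed hydroxyl can attack its own ester (5-exo ring closure back to the butenolide) before it is acylated. The fallback sets out from 22 and comes back at 24, and builds the Z alkene by olefination with the acyloxy group already in place, so no free Z-hydroxy ester is handled. Alkylation of 22 with 2-bromo-1,1-diethoxyethane (Cs2CO3, DMF) gives 2,2-diethoxyethyl angelate F8, and aqueous CF3CO2H gives 2-oxoethyl angelate F9. 2-Bromopropanoyl bromide and 4-methoxybenzyl alcohol give 4-methoxybenzyl 2-bromopropanoate F10, and a Michaelis–Becker reaction with diphenyl phosphite (NaH, THF) gives 4-methoxybenzyl 2-(diphenoxyphosphoryl)propanoate F11. The Z-selective Horner–Wadsworth–Emmons reaction of the diaryl phosphonate F11 with F9 (NaH, THF, −78 °C) gives 24.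

Further compounds
F1 | step 5 | 4a,5-dimethyl-4,4a,7,8-tetrahydronaphthalen-2(3H)-one, C5 as in 9 (C3=C4 and C9=C10, C8 ketone) | CC1=CCCC2=CC(=O)CC[C@]12C
F2 | step 5 | trans-fused trimethylsilyl enol ether (C8=C9, 10α-H, C3=C4 kept) | CC1=CCC[C@H]2C=C(O[Si](C)(C)C)CC[C@]12C
F3 | step 5 | 9α-hydroxy-4,5-dimethyl-trans-octal-3-en-8-one (10α-H) | CC1=CCC[C@H]2[C@H](O)C(=O)CC[C@]12C
F4 | step 5 | 9α-(tert-butyldimethylsilyloxy) ether of F3 | CC1=CCC[C@H]2[C@H](O[Si](C)(C)C(C)(C)C)C(=O)CC[C@]12C
F5 | step 5 | 3α,4α-epoxide of F4 | O1[C@@H]2CC[C@H]3[C@H](O[Si](C)(C)C(C)(C)C)C(=O)CC[C@]3(C)[C@]12C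
F6 | step 13 | 3-ketone from 18 (3,8-dione, 9α-silyloxy, 4β-CH3) | O=C1CC[C@H]2[C@H](O[Si](C)(C)C(C)(C)C)C(=O)C(=C(C)C)C[C@]2(C)[C@H]1C
F7 | step 13 | 3β (axial) alcohol, C3 epimer of 18 | O[C@H]1CC[C@H]2[C@H](O[Si](C)(C)C(C)(C)C)C(=O)C(=C(C)C)C[C@]2(C)[C@H]1C
F8 | step 11 | 2,2-diethoxyethyl (Z)-2-methylbut-2-enoate | C/C=C(/C)C(=O)OCC(OCC)OCC
F9 | step 11 | 2-oxoethyl (Z)-2-methylbut-2-enoate | C/C=C(/C)C(=O)OCC=O
F10 | step 11 | 4-methoxybenzyl 2-bromopropanoate | CC(Br)C(=O)OCc1ccc(OC)cc1
F11 | step 11 | 4-methoxybenzyl 2-(diphenoxyphosphoryl)propanoate | CC(C(=O)OCc1ccc(OC)cc1)P(=O)(Oc1ccccc1)Oc1ccccc1
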